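The dihydrofuran ring is opened at O1–C2 and C3–C3a. This leads back to iodoresorcinol ketone 2 and the silyl-protected allenyl carbinol 7. One asymmetric palladium-catalysed [3+2] heteroannulation joins C3a to the central allene carbon (C3) and O1 to the substituted terminus (C2, bearing branched C1'), closing the ring and setting C2. It exploits the ortho pair O1/C3a on the benzene ring facing the contiguous C2–C3 unit. The C3 oxygen stays latent in the exocyclic methylene that the annulation leaves behind. Ozonolysis, hydride delivery anti to C1', angeloylation and conversion of CMe2O into the acetoxymethylvinyl group complete the target.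

Key step: step 4

Assumption: the sense of induction of the bis(oxazoline) ligand must be settled by a trial run, so wherever (4S) is written the antipode that gives (2S)-8 is meant. Any residual minor enantiomer is to be removed by recrystallising diol 13.

Remark: the target is (2R,3R) with C2 and C3 substituents cis. The C2 descriptor alternates between S and R along the route only because CIP ranks of C1' and C3 change; the spatial arrangement stays the same.

Step 1
Reactants: 1 2,4-dihydroxyacetophenone
Product: 2 1-(2,4-dihydroxy-5-iodophenyl)ethanone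
Conditions: ICl (1.0 equiv), AcOH, rt
Reagents that add atoms: iodine monochloride, ClI
Why: Electrophilic aromatic iodination (SEAr): in acidic medium the un-ionised resorcinol ketone is attacked at the open C5 position, ortho to the 4-OH and para to the 2-OH, rather than at C3, which is wedged between the two hydroxyl groups.

Step 2
Reactants: 3 2-methylbut-3-yn-2-ol; 4 formaldehyde (as paraformaldehyde)
Product: 6 2-methylpenta-3,4-dien-2-ol, via Mannich base 5 (not isolated)
Conditions: (CH2O)n, CuBr (0.4 equiv), i-Pr2NH, 1,4-dioxane, reflux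
Reagents that add atoms: none
Why: Crabbé allene homologation: CuBr-mediated Mannich coupling of alkyne, formaldehyde and amine gives propargylamine 5, whose isopropyl methine hydrogen then passes to the alkyne carbon in a copper-assisted retro-imino-ene step that expels the imine and leaves the terminal allene, a sequence that tolerates free tertiary propargylic alcohols.

Step 3
Reactants: 6 2-methylpenta-3,4-dien-2-ol
Product: 7 triethyl[(2-methylpenta-3,4-dien-2-yl)oxy]silane
Conditions: Et3SiOTf, 2,6-lutidine, CH2Cl2, 0 °C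
Reagents that add atoms: triethylsilyl trifluoromethanesulfonate, CC[Si](CC)(CC)OS(=O)(=O)C(F)(F)F
Why: Silyl triflate silylation of a hindered tertiary alcohol under a non-nucleophilic base; the ether masks a hydroxyl that would otherwise compete as a nucleophile in step 4 and would allow retro-aldol cleavage at the ketone stage of step 6.

Step 4
Reactants: 2 1-(2,4-dihydroxy-5-iodophenyl)ethanone; 7 triethyl[(2-methylpenta-3,4-dien-2-yl)oxy]silane
Product: 8 1-[(2S)-6-hydroxy-3-methylidene-2-[2-(triethylsilyloxy)propan-2-yl]-2,3-dihydro-1-benzofuran-5-yl]ethanone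
Conditions: Pd(OAc)2 (5 mol %), 2,2'-(propane-2,2-diyl)bis[(4S)-4-phenyl-4,5-dihydrooxazole] (10 mol %), Ag3PO4 (1.2 equiv), 7 (3 equiv), DMF, 90 °C
Reagents that add atoms: none
Why: Zerovalent palladium, formed in situ from Pd(OAc)2 and the ligand, inserts into the C–I bond of 2, Ag3PO4 removes iodide, and syn-carbopalladation of 7 places the aryl group on the central allene carbon (C3a–C3), leaving a cationic η3-allyl complex that spans CH2, C3 and C2. The closest known reaction type is the Larock heteroannulation of 1,2-dienes by ortho-iodophenols, including its enantioselective bis(oxazoline) variant run with Pd(OAc)2 and Ag3PO4 in DMF. The phenoxide derived from the 4-OH then attacks C2 on the face away from the metal, formally a 5-exo-tet displacement of palladium, which closes the dihydrofuran ring (O1–C2) and leaves C3=CH2 exocyclic. C2 is set in this C–O bond formation: the two diastereomeric allyl complexes equilibrate by π–σ–π slippage through the unsubstituted CH2 terminus, and the twofold-symmetric ligand decides which of them is captured faster. Two selectivities are needed: attack at the substituted rather than the CH2 terminus (both would give five-membered rings), favoured by the greater cationic character of the substituted terminus in the halide-free N,N-ligated complex, and use of only one hydroxyl, secured because the 4-OH alone is ortho to iodine and is the more acidic, while the 2-OH is hydrogen-bonded to the acetyl group and para to the metal-bearing carbon. The carbinol oxygen is carried as a silyl ether so that it can neither act as a rival nucleophile (oxirane or dihydrofuran formation) nor ionise as an ester would, and the silver salt also curbs palladium hydride migration of the exocyclic alkene into the aromatic 3-methylbenzofuran, which would erase C2.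

Step 5
Reactants: 8 1-[(2S)-6-hydroxy-3-methylidene-2-[2-(triethylsilyloxy)propan-2-yl]-2,3-dihydro-1-benzofuran-5-yl]ethanone
Product: 9 1-[(2S)-3-methylidene-2-[2-(triethylsilyloxy)propan-2-yl]-6-(triisopropylsilyloxy)-2,3-dihydro-1-benzofuran-5-yl]ethanone
Conditions: i-Pr3SiOTf, 2,6-lutidine, CH2Cl2, −78 → 0 °C
Reagents that add atoms: triisopropylsilyl trifluoromethanesulfonate, CC(C)[Si](OS(=O)(=O)C(F)(F)F)(C(C)C)C(C)C
Why: Silylation of the only free hydroxyl: the bulky aryl silyl ether stops phenoxide formation in step 6 (which would deactivate the para C3 ketone and steer borohydride to the acetyl group), screens the ortho acetyl carbonyl, blocks O-acylation in steps 8 and 11, and prevents base-induced expulsion of the para-benzylic ester as a quinone methide.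

Step 6
Reactants: 9 1-[(2S)-3-methylidene-2-[2-(triethylsilyloxy)propan-2-yl]-6-(triisopropylsilyloxy)-2,3-dihydro-1-benzofuran-5-yl]ethanone
Product: 12 1-[(2S,3R)-3-hydroxy-2-[2-(triethylsilyloxy)propan-2-yl]-6-(triisopropylsilyloxy)-2,3-dihydro-1-benzofuran-5-yl]ethanone (2,3-cis), via spiro-ozonide 10 (not isolated), via C3 ketone 11 (not isolated)
Conditions: O3, CH2Cl2, −78 °C (Sudan Red 7B end point); PPh3, −78 → 0 °C; then MeOH, CeCl3·7H2O, NaBH4 (limiting), −78 °C
Reagents that add atoms: ozone, [O-][O+]=O
Why: Criegee ozonolysis of the only C=C bond followed by Luche reduction in the same flask: hydride reaches the planar C3 carbonyl from the face opposite the bulky C2 substituent, so the new hydroxyl ends cis to it (3R); the α-aryloxy five-ring ketone is more electrophilic than the doubly oxygen-donated acetyl group shielded by the ortho silyloxy group, and the cold, cerium-buffered, non-basic medium together with non-isolation of 11 keeps the acidic C2–H from enolising.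

Step 7
Reactants: 12 1-[(2S,3R)-3-hydroxy-2-[2-(triethylsilyloxy)propan-2-yl]-6-(triisopropylsilyloxy)-2,3-dihydro-1-benzofuran-5-yl]ethanone
Product: 13 1-[(2S,3R)-3-hydroxy-2-(2-hydroxypropan-2-yl)-6-(triisopropylsilyloxy)-2,3-dihydro-1-benzofuran-5-yl]ethanone
Conditions: HF·pyridine, pyridine, THF, 0 °C
Reagents that add atoms: none
Why: Fluoride-mediated desilylation under mildly acidic conditions, where the small alkyl triethylsilyl ether is cleaved far faster than the bulky aryl triisopropylsilyl ether; done at this point it relieves crowding next to C3–OH, makes any silyl migration in step 6 irrelevant and spares the later angelate this treatment.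

Step 8
Reactants: 13 1-[(2S,3R)-3-hydroxy-2-(2-hydroxypropan-2-yl)-6-(triisopropylsilyloxy)-2,3-dihydro-1-benzofuran-5-yl]ethanone; 14 angelic acid
Product: 16 (2S,3R)-5-acetyl-2-(2-hydroxypropan-2-yl)-6-(triisopropylsilyloxy)-2,3-dihydro-1-benzofuran-3-yl (Z)-2-methylbut-2-enoate, via mixed anhydride 15 (not isolated)
Conditions: 14, 2,4,6-trichlorobenzoyl chloride, Et3N, toluene, rt; then 13, 75 °C
Reagents that add atoms: none
Why: Yamaguchi-type mixed-anhydride esterification run thermally without a nucleophilic pyridine catalyst, the standard way to make angelates, since no reversible conjugate addition to the acyl donor can turn the Z-alkene into the tiglate; the alcohol attacks the angeloyl carbonyl because the aroyl one is flanked by two chlorines, the tertiary carbinol is too hindered to react, and the C3–O bond is untouched so configuration is kept.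

Step 9
Reactants: 16 (2S,3R)-5-acetyl-2-(2-hydroxypropan-2-yl)-6-(triisopropylsilyloxy)-2,3-dihydro-1-benzofuran-3-yl (Z)-2-methylbut-2-enoate
Product: 17 (2R,3R)-5-acetyl-2-(prop-1-en-2-yl)-6-(triisopropylsilyloxy)-2,3-dihydro-1-benzofuran-3-yl (Z)-2-methylbut-2-enoate
Conditions: methyl N-(triethylammoniosulfonyl)carbamate (Burgess reagent), toluene, 50 °C
Reagents that add atoms: none
Why: Burgess dehydration: the tertiary sulfamate collapses by neutral syn-elimination (Ei), taking one of the six exposed methyl hydrogens in preference to the single hindered, oxygen-deactivated C2–H, as is usual for 2-(2-hydroxypropan-2-yl)dihydrobenzofurans, and the absence of acid or strong base protects the benzylic angelate from ionisation or elimination to the benzofuran.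

Step 10
Reactants: 17 (2R,3R)-5-acetyl-2-(prop-1-en-2-yl)-6-(triisopropylsilyloxy)-2,3-dihydro-1-benzofuran-3-yl (Z)-2-methylbut-2-enoate
Product: 18 (2R,3R)-5-acetyl-2-(3-hydroxyprop-1-en-2-yl)-6-(triisopropylsilyloxy)-2,3-dihydro-1-benzofuran-3-yl (Z)-2-methylbut-2-enoate
Conditions: SeO2 (0.3 equiv), t-BuOOH (decane solution), CH2Cl2, 0 °C → rt
Reagents that add atoms: selenium dioxide, O=[Se]=O (oxygen carrier); tert-butyl hydroperoxide, CC(C)(C)OO (terminal oxygen source)
Why: Catalytic SeO2 allylic oxidation (ene reaction then [2,3]-sigmatropic shift, Riley type): selenium attacks the most electron-rich alkene, the 1,1-disubstituted isopropenyl group, and engages the methyl hydrogens rather than the hindered C2–H, while the conjugated angelate alkene is deactivated and the acetyl methyl needs stoichiometric SeO2 and heat to react.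

Step 11
Reactants: 18 (2R,3R)-5-acetyl-2-(3-hydroxyprop-1-en-2-yl)-6-(triisopropylsilyloxy)-2,3-dihydro-1-benzofuran-3-yl (Z)-2-methylbut-2-enoate
Product: 19 (2R,3R)-2-(3-acetoxyprop-1-en-2-yl)-5-acetyl-6-(triisopropylsilyloxy)-2,3-dihydro-1-benzofuran-3-yl (Z)-2-methylbut-2-enoate
Conditions: Ac2O, pyridine, 4-(dimethylamino)pyridine (cat.), CH2Cl2, 0 °C
Reagents that add atoms: acetic anhydride, CC(=O)OC(C)=O
Why: Nucleophile-catalysed acetylation of the only free hydroxyl, a primary allylic alcohol, under conditions that leave the alkyl angelate, the silyl ether and both stereocentres untouched.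

Step 12
Reactants: 19 (2R,3R)-2-(3-acetoxyprop-1-en-2-yl)-5-acetyl-6-(triisopropylsilyloxy)-2,3-dihydro-1-benzofuran-3-yl (Z)-2-methylbut-2-enoate
Product: 20 (2R,3R)-2-(3-acetoxyprop-1-en-2-yl)-5-acetyl-6-hydroxy-2,3-dihydro-1-benzofuran-3-yl (Z)-2-methylbut-2-enoate (target)
Conditions: Bu4NF, AcOH (1 equiv each), THF, 0 °C
Reagents that add atoms: none
Why: Fluoride cleavage of an aryl silyl ether activated by its ortho acetyl group, orthogonal to both esters; the acetic acid buffer protonates the phenoxide at once, so that it neither expels the para-benzylic angelate as a quinone methide nor transesterifies, and the freed phenol is locked by hydrogen bonding to the acetyl oxygen.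

Compound list
1 | 2,4-dihydroxyacetophenone | CC(=O)c1ccc(O)cc1O | starting material
2 | 1-(2,4-dihydroxy-5-iodophenyl)ethanone | CC(=O)c1cc(I)c(O)cc1O | intermediate
3 | 2-methylbut-3-yn-2-ol | CC(C)(O)C#C | starting material
4 | formaldehyde (as paraformaldehyde) | C=O | starting material
5 | 5-(diisopropylamino)-2-methylpent-3-yn-2-ol (Mannich base, not isolated) | CC(C)(O)C#CCN(C(C)C)C(C)C | intermediate
6 | 2-methylpenta-3,4-dien-2-ol | CC(C)(O)C=C=C | intermediate
7 | triethyl[(2-methylpenta-3,4-dien-2-yl)oxy]silane | CC(C)(O[Si](CC)(CC)CC)C=C=C | intermediate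
8 | 1-[(2S)-6-hydroxy-3-methylidene-2-[2-(triethylsilyloxy)propan-2-yl]-2,3-dihydro-1-benzofuran-5-yl]ethanone | CC(C)(O[Si](CC)(CC)CC)[C@H]1Oc2cc(O)c(C(C)=O)cc2C1=C | intermediate
9 | 1-[(2S)-3-methylidene-2-[2-(triethylsilyloxy)propan-2-yl]-6-(triisopropylsilyloxy)-2,3-dihydro-1-benzofuran-5-yl]ethanone | CC(C)(O[Si](CC)(CC)CC)[C@H]1Oc2cc(O[Si](C(C)C)(C(C)C)C(C)C)c(C(C)=O)cc2C1=C | intermediate
10 | secondary ozonide of 9: spiro-1,2,4-trioxolane at C3, (2R), spiro centre undefined (not isolated) | CC(C)(O[Si](CC)(CC)CC)[C@H]1Oc2cc(O[Si](C(C)C)(C(C)C)C(C)C)c(C(C)=O)cc2C13OCOO3 | intermediate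
11 | (2R)-5-acetyl-2-[2-(triethylsilyloxy)propan-2-yl]-6-(triisopropylsilyloxy)-1-benzofuran-3(2H)-one (not isolated) | CC(C)(O[Si](CC)(CC)CC)[C@H]1Oc2cc(O[Si](C(C)C)(C(C)C)C(C)C)c(C(C)=O)cc2C1=O | intermediate
12 | 1-[(2S,3R)-3-hydroxy-2-[2-(triethylsilyloxy)propan-2-yl]-6-(triisopropylsilyloxy)-2,3-dihydro-1-benzofuran-5-yl]ethanone | CC(C)(O[Si](CC)(CC)CC)[C@H]1Oc2cc(O[Si](C(C)C)(C(C)C)C(C)C)c(C(C)=O)cc2[C@H]1O | intermediate
13 | 1-[(2S,3R)-3-hydroxy-2-(2-hydroxypropan-2-yl)-6-(triisopropylsilyloxy)-2,3-dihydro-1-benzofuran-5-yl]ethanone | CC(C)(O)[C@H]1Oc2cc(O[Si](C(C)C)(C(C)C)C(C)C)c(C(C)=O)cc2[C@H]1O | intermediate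
14 | angelic acid, (Z)-2-methylbut-2-enoic acid | C/C=C(/C)C(=O)O | starting material
15 | (Z)-2-methylbut-2-enoic 2,4,6-trichlorobenzoic anhydride (not isolated) | C/C=C(/C)C(=O)OC(=O)c1c(Cl)cc(Cl)cc1Cl | intermediate
16 | (2S,3R)-5-acetyl-2-(2-hydroxypropan-2-yl)-6-(triisopropylsilyloxy)-2,3-dihydro-1-benzofuran-3-yl (Z)-2-methylbut-2-enoate | CC(C)(O)[C@H]1Oc2cc(O[Si](C(C)C)(C(C)C)C(C)C)c(C(C)=O)cc2[C@H]1OC(=O)/C(C)=C\C | intermediate
17 | (2R,3R)-5-acetyl-2-(prop-1-en-2-yl)-6-(triisopropylsilyloxy)-2,3-dihydro-1-benzofuran-3-yl (Z)-2-methylbut-2-enoate | C=C(C)[C@H]1Oc2cc(O[Si](C(C)C)(C(C)C)C(C)C)c(C(C)=O)cc2[C@H]1OC(=O)/C(C)=C\C | intermediate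
18 | (2R,3R)-5-acetyl-2-(3-hydroxyprop-1-en-2-yl)-6-(triisopropylsilyloxy)-2,3-dihydro-1-benzofuran-3-yl (Z)-2-methylbut-2-enoate | C=C(CO)[C@H]1Oc2cc(O[Si](C(C)C)(C(C)C)C(C)C)c(C(C)=O)cc2[C@H]1OC(=O)/C(C)=C\C | intermediate
19 | (2R,3R)-2-(3-acetoxyprop-1-en-2-yl)-5-acetyl-6-(triisopropylsilyloxy)-2,3-dihydro-1-benzofuran-3-yl (Z)-2-methylbut-2-enoate | C=C(COC(C)=O)[C@H]1Oc2cc(O[Si](C(C)C)(C(C)C)C(C)C)c(C(C)=O)cc2[C@H]1OC(=O)/C(C)=C\C | intermediate
20 | (2R,3R)-2-(3-acetoxyprop-1-en-2-yl)-5-acetyl-6-hydroxy-2,3-dihydro-1-benzofuran-3-yl (Z)-2-methylbut-2-enoate | C=C(COC(C)=O)[C@H]1Oc2cc(O)c(C(C)=O)cc2[C@H]1OC(=O)/C(C)=C\C | target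

Total step count: 12. Longest linear sequence: 11 (steps 2 to 12).

Steps most likely to fail

Step 4 (key step). The phenoxide may capture the allyl complex at its unhindered CH2 terminus. The bulk and the inductive pull of the neighbouring silyloxy-bearing quaternary carbon both push in that direction. The ligand may also discriminate the two faces incompletely.

The fallback sets out from 2 and comes back at 9. It makes the two ring bonds one after the other and takes the stereocentre from a reagent-controlled epoxidation.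
- 4-Methylpenta-1,3-diene is epoxidised at its trisubstituted double bond by Shi epoxidation (1,2:4,5-di-O-isopropylidene-β-D-erythro-hexo-2,3-diulo-2,6-pyranose, KHSO5, K2CO3, MeCN–dimethoxymethane–water, 0 °C). This gives (2R)-2-ethenyl-3,3-dimethyloxirane F1, the sense expected by analogy with trisubstituted styrenes.
- The 4-phenoxide of 2 (Cs2CO3, DMF, 60 °C) opens it by SN2 attack at the secondary allylic carbon with inversion. The product is 1-[2-hydroxy-4-{[(3S)-2-hydroxy-2-methylpent-4-en-3-yl]oxy}-5-iodophenyl]ethanone F2.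
- i-Pr3SiCl with imidazole caps the remaining phenol to give the aryl triisopropylsilyl ether F3.
- Et3SiOTf with 2,6-lutidine caps the tertiary carbinol to give the bis-silyl ether F4.
- A 5-exo-trig Mizoroki–Heck cyclisation (Pd(OAc)2, PPh3, Ag2CO3, MeCN, 70 °C) forms C3a–C3, and β-hydride loss from C3 delivers 9.

Step 6. Hydride may also be delivered to the acetyl carbonyl. The transient ketone may enolise towards the aromatic 3-hydroxybenzofuran tautomer, which would erode C2 or expel silanolate.

The fallback sets out from 9 and comes back at 16. It takes the acetyl group out of play before the alkene is cleaved.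
- NaBH4 with CeCl3·7H2O in MeOH at 0 °C reduces 9 to the 1-hydroxyethyl compound F5, an inconsequential epimer mixture.
- Et3SiCl with imidazole gives its triethylsilyl ether F6.
- Ozonolysis passes through the spiro-ozonide F7, and PPh3 converts it into the C3 ketone F8.
- An excess of NaBH4 at −78 °C then gives the cis C3 alcohol F9 with no competing carbonyl and the shortest possible lifetime of the ketone.
- Thermal acylation with mixed anhydride 15 gives the angelate F10.
- HF·pyridine removes both alkyl silyl groups to give the diol angelate F11.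
- Dess–Martin periodinane oxidises the only secondary alcohol back to the acetyl group, which is 16.

Step 10. The reaction may stall at partial conversion. It may also over-oxidise to the enal, or the acidic selenium species may slowly ionise the benzylic angelate.

The fallback sets out from 17 and comes back at 19, bypassing 18. It replaces C–H oxygenation by chlorination and substitution.
- Ene-type allylic chlorination (N-chlorosuccinimide, PhSeCl cat., CH2Cl2, rt) gives the 2-(3-chloroprop-1-en-2-yl) compound F12.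
- SN2 displacement with CsOAc in DMF at rt installs the acetate directly.

Further compounds
F1 | step 4 | (2R)-2-ethenyl-3,3-dimethyloxirane | CC1(C)[C@H](O1)C=C
F2 | step 4 | 1-[2-hydroxy-4-{[(3S)-2-hydroxy-2-methylpent-4-en-3-yl]oxy}-5-iodophenyl]ethanone | CC(C)(O)[C@@H](Oc1cc(O)c(C(C)=O)cc1I)C=C
F3 | step 4 | 1-[4-{[(3S)-2-hydroxy-2-methylpent-4-en-3-yl]oxy}-5-iodo-2-(triisopropylsilyloxy)phenyl]ethanone | CC(C)(O)[C@@H](Oc1cc(O[Si](C(C)C)(C(C)C)C(C)C)c(C(C)=O)cc1I)C=C
F4 | step 4 | 1-[5-iodo-4-{[(3S)-2-methyl-2-(triethylsilyloxy)pent-4-en-3-yl]oxy}-2-(triisopropylsilyloxy)phenyl]ethanone | CC(C)(O[Si](CC)(CC)CC)[C@@H](Oc1cc(O[Si](C(C)C)(C(C)C)C(C)C)c(C(C)=O)cc1I)C=C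
F5 | step 6 | 1-[(2S)-3-methylidene-2-[2-(triethylsilyloxy)propan-2-yl]-6-(triisopropylsilyloxy)-2,3-dihydro-1-benzofuran-5-yl]ethanol (carbinol epimers) | CC(C)(O[Si](CC)(CC)CC)[C@H]1Oc2cc(O[Si](C(C)C)(C(C)C)C(C)C)c(C(C)O)cc2C1=C
F6 | step 6 | triethylsilyl ether of F5 | CC(C)(O[Si](CC)(CC)CC)[C@H]1Oc2cc(O[Si](C(C)C)(C(C)C)C(C)C)c(C(C)O[Si](CC)(CC)CC)cc2C1=C
F7 | step 6 | secondary ozonide of F6 (spiro-1,2,4-trioxolane at C3) | CC(C)(O[Si](CC)(CC)CC)[C@H]1Oc2cc(O[Si](C(C)C)(C(C)C)C(C)C)c(C(C)O[Si](CC)(CC)CC)cc2C13OCOO3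
F8 | step 6 | (2R)-2-[2-(triethylsilyloxy)propan-2-yl]-5-[1-(triethylsilyloxy)ethyl]-6-(triisopropylsilyloxy)-1-benzofuran-3(2H)-one | CC(C)(O[Si](CC)(CC)CC)[C@H]1Oc2cc(O[Si](C(C)C)(C(C)C)C(C)C)c(C(C)O[Si](CC)(CC)CC)cc2C1=O
F9 | step 6 | (2S,3R)-2-[2-(triethylsilyloxy)propan-2-yl]-5-[1-(triethylsilyloxy)ethyl]-6-(triisopropylsilyloxy)-2,3-dihydro-1-benzofuran-3-ol | CC(C)(O[Si](CC)(CC)CC)[C@H]1Oc2cc(O[Si](C(C)C)(C(C)C)C(C)C)c(C(C)O[Si](CC)(CC)CC)cc2[C@H]1O
F10 | step 6 | (Z)-2-methylbut-2-enoate (angelate) of F9 | CC(C)(O[Si](CC)(CC)CC)[C@H]1Oc2cc(O[Si](C(C)C)(C(C)C)C(C)C)c(C(C)O[Si](CC)(CC)CC)cc2[C@H]1OC(=O)/C(C)=C\C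
F11 | step 6 | (2S,3R)-5-(1-hydroxyethyl)-2-(2-hydroxypropan-2-yl)-6-(triisopropylsilyloxy)-2,3-dihydro-1-benzofuran-3-yl (Z)-2-methylbut-2-enoate | CC(C)(O)[C@H]1Oc2cc(O[Si](C(C)C)(C(C)C)C(C)C)c(C(C)O)cc2[C@H]1OC(=O)/C(C)=C\C
F12 | step 10 | (2R,3R)-5-acetyl-2-(3-chloroprop-1-en-2-yl)-6-(triisopropylsilyloxy)-2,3-dihydro-1-benzofuran-3-yl (Z)-2-methylbut-2-enoate | C=C(CCl)[C@H]1Oc2cc(O[Si](C(C)C)(C(C)C)C(C)C)c(C(C)=O)cc2[C@H]1OC(=O)/C(C)=C\C
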